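**Retrosynthetic overview**
- The C6 prenyl group goes on last, by Stille coupling on a 6-bromo-isoflavanone, with the 2'-OH unmasked in the same flask (late aromatic prenylation, as in the plant).
- The isoflavanone C ring comes from a 2-methoxyisoflavanone (O-methyl analogue of the biosynthetic 2-hydroxyisoflavanone) by reductive removal of the C2 oxygen, leaving C3 untouched.
- The 2-methoxyisoflavanone comes from an α-aryl-β-ketoacetal, made by an enantioselective oxidative 1,2-aryl shift of a 2'-hydroxychalcone with a chiral aryl-λ3-iodane; this step sets C3 as (S).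
- The chalcone comes from Claisen–Schmidt condensation of 5-bromopaeonol with 2-hydroxy-4-methoxybenzaldehyde, followed by silylation of the B-ring phenol.
- Ring order: rings A and B are bought; the pyranone C ring is the only ring formed, and it closes after the aryl shift.

The C2-symmetric lactate iodane (stereochemistry not shown), COC(=O)C(C)Oc1cccc(OC(C)C(=O)OC)c1I(OC(C)=O)OC(C)=O, is defined as the enantiomer that gives the (S) centre; which one is needed is found by checking the first isoflavanone, and either hand of the reagent is available from the corresponding methyl lactate.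
Assumption: 5-bromopaeonol, the aldehyde and the prenylstannane are bought; the iodane is a known reagent (2-iodoresorcinol plus methyl lactate by Mitsunobu, then oxidation) and its iodoarene is recovered.

**Step 1**
Reactants: 1 1-(5-bromo-2-hydroxy-4-methoxyphenyl)ethan-1-one; 2 2-hydroxy-4-methoxybenzaldehyde
Product: 3 (E)-1-(5-bromo-2-hydroxy-4-methoxyphenyl)-3-(2-hydroxy-4-methoxyphenyl)prop-2-en-1-one
Conditions: KOH (50% aq, 10 equiv), EtOH, rt, 48–72 h, dark; then 1 M HCl to pH 5, 0 °C
Reagents that add atoms: none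
Why: Claisen–Schmidt (crossed aldol) condensation, in which the ketone enolate adds to the non-enolisable aldehyde and E1cB dehydration gives the conjugated E-enone, while the aryl bromide and methyl ethers are inert to aqueous KOH.

**Step 2**
Reactants: 3 (E)-1-(5-bromo-2-hydroxy-4-methoxyphenyl)-3-(2-hydroxy-4-methoxyphenyl)prop-2-en-1-one
Product: 4 (E)-1-(5-bromo-2-hydroxy-4-methoxyphenyl)-3-[2-(tert-butyldimethylsilyloxy)-4-methoxyphenyl]prop-2-en-1-one
Conditions: TBSCl (1.05 equiv), imidazole (2.2 equiv), DMF, 0 °C to rt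
Reagents that add atoms: tert-butyldimethylsilyl chloride, CC(C)(C)[Si](C)(C)Cl
Why: Chemoselective phenol silylation, because the 2'-OH is locked in a hydrogen bond to the ketone and does not react, so only the B-ring phenol is capped; this keeps that oxygen from closing onto the acetal carbon later (which would give a benzofuran).

**Step 3**
Reactants: 4 (E)-1-(5-bromo-2-hydroxy-4-methoxyphenyl)-3-[2-(tert-butyldimethylsilyloxy)-4-methoxyphenyl]prop-2-en-1-one
Product: 5 (2S)-1-(5-bromo-2-hydroxy-4-methoxyphenyl)-2-[2-(tert-butyldimethylsilyloxy)-4-methoxyphenyl]-3,3-dimethoxypropan-1-one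
Conditions: lactate aryl-λ3-iodane diacetate (1.3 equiv, of the enantiomeric series that gives (2S)-5), TMSOTf (2.6 equiv), MeOH (4 equiv), CH2Cl2/CF3CH2OH 10:1, −78 to −40 °C; aq NaHCO3 at −40 °C
Reagents that add atoms: methanol, CO
Why: Enantioselective iodine(III)-mediated oxidative 1,2-aryl migration of a chalcone (the chiral-iodane version of the thallium(III) isoflavone rearrangement and the chemical counterpart of 2-hydroxyisoflavanone synthase): the chiral iodane binds one face at C-α, MeOH adds anti at the benzylic carbon, and the electron-rich aryl group shifts to C-α with inversion as the iodoarene leaves, so the reagent sets the future C3 as (S), and the cation left behind is trapped by MeOH as the dimethyl acetal; the reaction is known for simple chalcones and is extended here to a hydrogen-bonded 2'-hydroxychalcone whose phenol para position is blocked by Br.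

**Step 4**
Reactants: 5 (2S)-1-(5-bromo-2-hydroxy-4-methoxyphenyl)-2-[2-(tert-butyldimethylsilyloxy)-4-methoxyphenyl]-3,3-dimethoxypropan-1-one
Product: 7 (3S)-6-bromo-3-[2-(tert-butyldimethylsilyloxy)-4-methoxyphenyl]-7-methoxychroman-4-one, via cyclic 2-methoxy acetal 6 (not isolated)
Conditions: TMSOTf (0.2 equiv), CH2Cl2, −78 °C, 30 min; then Et3SiH (6 equiv), TMSOTf (2.0 equiv), −78 to −45 °C; aq NaHCO3 at −45 °C
Reagents that add atoms: none
Why: Proposed new method: catalytic TMSOTf ionises the dimethyl acetal and the chelated phenol closes the six-membered ring to the cyclic mixed acetal (the O-methyl analogue of 2-hydroxyisoflavanone), then stoichiometric TMSOTf removes the exocyclic OMe and the very electrophilic C2 aryloxycarbenium is captured by excess Et3SiH at −78 °C faster than the base-free medium can remove H-3 (the path to the isoflavone), while any ring-opened methoxycarbenium, being less electrophilic, re-closes rather than being reduced; C3 is not a reacting centre, so (S) is retained; the closest known chemistry is the Et3SiH/Lewis-acid ionic hydrogenation of 2-alkoxychromans and lactol ethers.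

**Step 5**
Reactants: 7 (3S)-6-bromo-3-[2-(tert-butyldimethylsilyloxy)-4-methoxyphenyl]-7-methoxychroman-4-one; 8 tributyl(3-methylbut-2-en-1-yl)stannane
Product: 10 (3S)-3-(2-hydroxy-4-methoxyphenyl)-7-methoxy-6-(3-methylbut-2-en-1-yl)chroman-4-one, via silyl ether 9 (not isolated)
Conditions: Pd(PPh3)4 (10 mol %), toluene, 90 °C, degassed; then MeOH, KHF2 (3 equiv), rt; filter
Reagents that add atoms: none
Why: Stille coupling, in which oxidative addition of the aryl bromide, allyl transfer from tin and reductive elimination at the less substituted allyl terminus give the linear prenyl arene under neutral conditions that do not enolise C3, after which KHF2 in MeOH cleaves the aryl silyl ether under weakly acidic conditions and precipitates the tin as its fluoride, so (S) at C3 is kept.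

**Compound list**
1 | 1-(5-bromo-2-hydroxy-4-methoxyphenyl)ethan-1-one (5-bromopaeonol) | CC(=O)c1cc(Br)c(OC)cc1O | starting material
2 | 2-hydroxy-4-methoxybenzaldehyde | O=Cc1ccc(OC)cc1O | starting material
3 | (E)-1-(5-bromo-2-hydroxy-4-methoxyphenyl)-3-(2-hydroxy-4-methoxyphenyl)prop-2-en-1-one | COc1ccc(/C=C/C(=O)c2cc(Br)c(OC)cc2O)c(O)c1 | intermediate
4 | (E)-1-(5-bromo-2-hydroxy-4-methoxyphenyl)-3-[2-(tert-butyldimethylsilyloxy)-4-methoxyphenyl]prop-2-en-1-one | COc1ccc(/C=C/C(=O)c2cc(Br)c(OC)cc2O)c(O[Si](C)(C)C(C)(C)C)c1 | intermediate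
5 | (2S)-1-(5-bromo-2-hydroxy-4-methoxyphenyl)-2-[2-(tert-butyldimethylsilyloxy)-4-methoxyphenyl]-3,3-dimethoxypropan-1-one | COc1ccc([C@@H](C(OC)OC)C(=O)c2cc(Br)c(OC)cc2O)c(O[Si](C)(C)C(C)(C)C)c1 | intermediate
6 | (3S)-6-bromo-3-[2-(tert-butyldimethylsilyloxy)-4-methoxyphenyl]-2,7-dimethoxychroman-4-one, both C2 epimers (not isolated) | COc1ccc([C@H]2C(OC)Oc3cc(OC)c(Br)cc3C2=O)c(O[Si](C)(C)C(C)(C)C)c1 | intermediate
7 | (3S)-6-bromo-3-[2-(tert-butyldimethylsilyloxy)-4-methoxyphenyl]-7-methoxychroman-4-one | COc1ccc([C@H]2COc3cc(OC)c(Br)cc3C2=O)c(O[Si](C)(C)C(C)(C)C)c1 | intermediate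
8 | tributyl(3-methylbut-2-en-1-yl)stannane | CCCC[Sn](CCCC)(CCCC)CC=C(C)C | starting material
9 | (3S)-3-[2-(tert-butyldimethylsilyloxy)-4-methoxyphenyl]-7-methoxy-6-(3-methylbut-2-en-1-yl)chroman-4-one (not isolated) | COc1ccc([C@H]2COc3cc(OC)c(CC=C(C)C)cc3C2=O)c(O[Si](C)(C)C(C)(C)C)c1 | intermediate
10 | (3S)-3-(2-hydroxy-4-methoxyphenyl)-7-methoxy-6-(3-methylbut-2-en-1-yl)chroman-4-one | COc1ccc([C@H]2COc3cc(OC)c(CC=C(C)C)cc3C2=O)c(O)c1 | target

**Totals**
Total step count: 5. Longest linear sequence: 5 steps (1 or 2 → 3 → 4 → 5 → 7 → 10).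

**Steps most likely to fail, with fallbacks**

Step 3 (the free 2'-phenol or the bulky silyloxy aryl group may lower yield or ee with the chiral iodane). The fallback sets out from 4 and comes back at 7: the stereocentre is no longer set in the aryl shift but afterwards, by dynamic kinetic resolution. Chalcone 4 is rearranged with achiral PhI(OH)OTs in MeOH/HC(OMe)3 to the racemic acetal F1. The conditions of step 4 take it through the racemic cyclic acetal F2 to the racemic isoflavanone F3. Asymmetric transfer hydrogenation with RuCl[(S,S)-TsDPEN](p-cymene) in HCO2H/Et3N at 40 °C, where the amine racemises C3 while one enantiomer is reduced, is expected to give the cis-(3S,4S)-isoflavan-4-ol F4. Dess–Martin oxidation buffered with NaHCO3 then returns 7.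

Step 4 (loss of H-3 from the C2 cation would give the isoflavone, and acid could erode C3). The fallback sets out from 5 and comes back at 9: the elimination is accepted and C3 is set last. CSA in toluene at 60 °C completes the dehydration, as the plant does, to the isoflavone F5. Stille coupling with 8 at this achiral stage gives the prenyl isoflavone F6. The same Ru–(S,S)-TsDPEN/HCO2H–Et3N system then performs conjugate reduction followed by carbonyl reduction with dynamic kinetic resolution, giving the cis-(3S,4S)-prenyl isoflavan-4-ol F7; the prenyl alkene is untouched. Dess–Martin oxidation gives 9, which is desilylated with KHF2 as in step 5.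

Step 5 (heating the enolisable α-aryl ketone with palladium could erode C3). The fallback sets out from 7 and comes back at 9: C3 is locked before the hot step. Luche reduction (NaBH4, CeCl3·7H2O, MeOH/THF, −40 °C) gives the isoflavan-4-ol F8 as C4 epimers, in which C3 is no longer α to a carbonyl. Stille coupling with 8 gives the prenyl isoflavan-4-ol F9. Dess–Martin oxidation returns 9, followed by KHF2 as in step 5.

**Further compounds**
F1 | step 3 | rac-1-(5-bromo-2-hydroxy-4-methoxyphenyl)-2-[2-(tert-butyldimethylsilyloxy)-4-methoxyphenyl]-3,3-dimethoxypropan-1-one | COc1ccc(C(C(OC)OC)C(=O)c2cc(Br)c(OC)cc2O)c(O[Si](C)(C)C(C)(C)C)c1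
F2 | step 3 | rac-6-bromo-3-[2-(tert-butyldimethylsilyloxy)-4-methoxyphenyl]-2,7-dimethoxychroman-4-one (not isolated) | COc1ccc(C2C(OC)Oc3cc(OC)c(Br)cc3C2=O)c(O[Si](C)(C)C(C)(C)C)c1
F3 | step 3 | rac-6-bromo-3-[2-(tert-butyldimethylsilyloxy)-4-methoxyphenyl]-7-methoxychroman-4-one | COc1ccc(C2COc3cc(OC)c(Br)cc3C2=O)c(O[Si](C)(C)C(C)(C)C)c1
F4 | step 3 | (3S,4S)-6-bromo-3-[2-(tert-butyldimethylsilyloxy)-4-methoxyphenyl]-7-methoxychroman-4-ol | COc1ccc([C@H]2COc3cc(OC)c(Br)cc3[C@H]2O)c(O[Si](C)(C)C(C)(C)C)c1
F5 | step 4 | 6-bromo-3-[2-(tert-butyldimethylsilyloxy)-4-methoxyphenyl]-7-methoxy-4H-chromen-4-one | COc1ccc(-c2coc3cc(OC)c(Br)cc3c2=O)c(O[Si](C)(C)C(C)(C)C)c1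
F6 | step 4 | 3-[2-(tert-butyldimethylsilyloxy)-4-methoxyphenyl]-7-methoxy-6-(3-methylbut-2-en-1-yl)-4H-chromen-4-one | COc1ccc(-c2coc3cc(OC)c(CC=C(C)C)cc3c2=O)c(O[Si](C)(C)C(C)(C)C)c1
F7 | step 4 | (3S,4S)-3-[2-(tert-butyldimethylsilyloxy)-4-methoxyphenyl]-7-methoxy-6-(3-methylbut-2-en-1-yl)chroman-4-ol | COc1ccc([C@H]2COc3cc(OC)c(CC=C(C)C)cc3[C@H]2O)c(O[Si](C)(C)C(C)(C)C)c1
F8 | step 5 | (3S)-6-bromo-3-[2-(tert-butyldimethylsilyloxy)-4-methoxyphenyl]-7-methoxychroman-4-ol, C4 epimers | COc1ccc([C@H]2COc3cc(OC)c(Br)cc3C2O)c(O[Si](C)(C)C(C)(C)C)c1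
F9 | step 5 | (3S)-3-[2-(tert-butyldimethylsilyloxy)-4-methoxyphenyl]-7-methoxy-6-(3-methylbut-2-en-1-yl)chroman-4-ol, C4 epimers | COc1ccc([C@H]2COc3cc(OC)c(CC=C(C)C)cc3C2O)c(O[Si](C)(C)C(C)(C)C)c1
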